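## Retrosynthetic overview
1. Norkurarinol (13) comes from acid removal of the MOM groups on a protected flavanone (12). The C-ring closes by oxa-Michael addition of the single free 2'-OH of chalcone 11, as in xanthohumol → isoxanthohumol, which fixes the 8-alkyl regiochemistry.
2. Chalcone 11 comes from Claisen–Schmidt condensation of the lavandulylated bis-MOM acetophenone 8 with bis-MOM-2,4-dihydroxybenzaldehyde 10.
3. Key disconnection: the aryl–CH2 bond. It is formed photochemically by blue-light decarboxylative C–H alkylation of commercial phloroacetophenone (6) with the N-hydroxyphthalimide (NHPI) ester 5. This gives a symmetric arene, so there is no C-3'/C-5' regiochemistry problem.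
4. Ester 5 and the lavandulyl (R)-stereocentre come from (R)-limonene oxide (1). The ring is cleaved, the acid is made, and MeMgBr converts the methyl ketone into the C(CH3)2OH group.
5. Ring order: both aromatic rings are bought, so the pyranone C-ring is the only ring formed, and it is formed last.

Assumptions:
- Commercial (+)-limonene oxide (cis/trans mixture) is used as is; the epoxide stereocentres are destroyed in Step 1.
- The remote lavandulyl stereocentre gives no useful induction at C-2, so the C-2 epimers are separated by HPLC in Step 10 (the 2S epimer is identified by CD).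

## Route

**Step 1**
Reactants: 1, (+)-limonene oxide ((4R), cis/trans mixture)
Product: 2, (3R)-3-isopropenyl-6-oxoheptanal
Conditions: H5IO6 (1.3 equiv), THF/H2O 4:1, 0 °C → rt, 2 h
Reagents that add atoms: water (O)
Why: Acid opens the epoxide to the diol in situ, and periodate cleaves it (Malaprade cleavage). C-4 is β to the aldehyde and cannot epimerise, so the (R)-centre is kept and both epoxide isomers converge on one product.

**Step 2**
Reactants: 2
Product: 3, (3R)-3-isopropenyl-6-oxoheptanoic acid
Conditions: NaClO2, NaH2PO4, 2-methyl-2-butene, tBuOH/H2O, rt, 3 h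
Reagents that add atoms: NaClO2 ([Na+].[O-]Cl=O)
Why: Pinnick oxidation. The alkene scavenger stops HOCl attack on the isopropenyl group, and the stereocentre is untouched.

**Step 3**
Reactants: 3
Product: 4, (3R)-6-hydroxy-6-methyl-3-isopropenylheptanoic acid
Conditions: MeMgBr (3 equiv), THF, −20 → 0 °C; quench with 1 M NaHSO4 to pH 3–4
Reagents that add atoms: MeMgBr (C[Mg]Br)
Why: The magnesium carboxylate is inert, so the Grignard adds only to the methyl ketone and gives the tertiary carbinol of the hydrated lavandulyl chain. The new carbinol carbon is not a stereocentre, and C-3 is not enolisable.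

**Step 4**
Reactants: 4
Product: 5, NHPI ester of 4
Conditions: N-hydroxyphthalimide (1.1 equiv), DIC (1.2 equiv), DMAP (10 mol%), CH2Cl2, rt, 3 h
Reagents that add atoms: N-hydroxyphthalimide (O=C1c2ccccc2C(=O)N1O)
Why: Carbodiimide esterification. The hindered tertiary alcohol does not compete.

**Step 5**
Reactants: 5 and 6, 2,4,6-trihydroxyacetophenone (3 equiv)
Product: 7, 1-{2,4,6-trihydroxy-3-[(2R)-5-hydroxy-5-methyl-2-(prop-1-en-2-yl)hexyl]phenyl}ethanone
Conditions: K2CO3 (1.5 equiv), DMSO (0.1 M), blue LEDs (456 nm), N2, 25 °C, 16 h
Reagents that add atoms: none (CO2 and phthalimide are lost)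
Why: Decarboxylative C–H alkylation gives the aryl–CH2 bond at C-3' (C-3' and C-5' are equivalent), and the radical sits on the CH2, not on the stereocentre. Proposed new method: the acylphloroglucinol phenolate (donor) and the NHPI ester (acceptor) form a visible-light-absorbing EDA complex. SET triggers N–O cleavage and loss of CO2 to give the primary β-branched alkyl radical. This adds ortho to the phenolate oxygen, and the resulting radical anion reduces the next NHPI ester (chain) before tautomerising to the phenol. The closest known reactions are EDA-complex decarboxylative C–H alkylation of indoles, enolates and naphthols, and Minisci alkylation. What is new is applying it to an unprotected acylphloroglucinol with a homoallylic primary radical that must be trapped before a 1,2-vinyl shift or 3-exo closure.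

**Step 6**
Reactants: 7
Product: 8, 1-{2-hydroxy-4,6-bis(methoxymethoxy)-3-[(2R)-5-hydroxy-5-methyl-2-(prop-1-en-2-yl)hexyl]phenyl}ethanone
Conditions: MOMCl (2.2 equiv), K2CO3 (4 equiv), acetone, 0 °C → rt, 12 h
Reagents that add atoms: MOMCl (ClCOC)
Why: Williamson-type O-alkylation. The acidic 4'-OH and the unhindered chelated 6'-OH react, while the 2'-OH is hindered by the adjacent lavandulyl group and chelated to the C=O, so it stays free. The tertiary alcohol is inert to K2CO3/MOMCl.

**Step 7**
Reactants: 9, 2,4-dihydroxybenzaldehyde
Product: 10, 2,4-bis(methoxymethoxy)benzaldehyde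
Conditions: MOMCl (2.5 equiv), iPr2NEt (3 equiv), CH2Cl2, 0 °C → rt, 12 h
Reagents that add atoms: MOMCl (ClCOC)
Why: Standard MOM protection of both phenols, so the B-ring phenolates do not shut down the aldol step.

**Step 8**
Reactants: 8 and 10
Product: 11, (E)-chalcone
Conditions: KOH (aq, 8 equiv), EtOH, rt, 48 h
Reagents that add atoms: none
Why: Claisen–Schmidt (aldol) condensation. The MOM ethers and the tertiary alcohol are base-stable, and the stereocentre is remote.

**Step 9**
Reactants: 11
Product: 12, MOM-protected flavanone, (2RS,2''R) epimers at C-2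
Conditions: NaOAc (5 equiv), EtOH, 80 °C, 48 h
Reagents that add atoms: none
Why: Intramolecular oxa-Michael (6-endo-trig) of the only free phenol (2'-OH) gives 8-alkyl regiochemistry, since the other A-ring oxygens are protected. C-2 forms as roughly a 1:1 epimer mixture because the lavandulyl stereocentre is remote, and the epimers are separated after deprotection in Step 10.

**Step 10**
Reactants: 12
Product: 13, norkurarinol
Conditions: 3 M HCl/MeOH 1:4, 40 °C, 4 h; then preparative C18 HPLC (MeCN/H2O, 0.1% HCO2H) to separate the 2S,2''R epimer from the 2R,2''R epimer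
Reagents that add atoms: none
Why: Acidic methanolysis of the four aryl MOM ethers. The flavanone is already closed, so the 5-OH cannot re-cyclise, and C-2 does not epimerise under acid. The (2S,2''R) diastereomer is isolated by achiral chromatography, and the (R)-lavandulyl centre is never touched.

## Compound list
1 | (+)-limonene oxide, (4R), cis/trans | CC12OC1C[C@@H](CC2)C(C)=C | starting material
2 | (3R)-3-isopropenyl-6-oxoheptanal | O=CC[C@@H](CCC(C)=O)C(C)=C | intermediate
3 | (3R)-3-isopropenyl-6-oxoheptanoic acid | OC(=O)C[C@@H](CCC(C)=O)C(C)=C | intermediate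
4 | (3R)-6-hydroxy-6-methyl-3-isopropenylheptanoic acid | OC(=O)C[C@@H](CCC(C)(C)O)C(C)=C | intermediate
5 | NHPI ester of 4 | O=C(ON1C(=O)c2ccccc2C1=O)C[C@@H](CCC(C)(C)O)C(C)=C | intermediate
6 | 2,4,6-trihydroxyacetophenone | CC(=O)c1c(O)cc(O)cc1O | starting material
7 | 3'-lavandulyl (hydrated) phloroacetophenone | C=C(C)[C@H](CCC(C)(C)O)Cc1c(O)cc(O)c(C(C)=O)c1O | intermediate
8 | 4',6'-bis-MOM ether of 7 | C=C(C)[C@H](CCC(C)(C)O)Cc1c(OCOC)cc(OCOC)c(C(C)=O)c1O | intermediate
9 | 2,4-dihydroxybenzaldehyde | O=Cc1ccc(O)cc1O | starting material
10 | 2,4-bis(MOM-oxy)benzaldehyde | O=Cc1ccc(OCOC)cc1OCOC | intermediate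
11 | tetra-MOM 2'-hydroxychalcone | C=C(C)[C@H](CCC(C)(C)O)Cc1c(OCOC)cc(OCOC)c(C(=O)/C=C/c2ccc(OCOC)cc2OCOC)c1O | intermediate
12 | tetra-MOM flavanone, C-2 epimer mixture | C=C(C)[C@H](CCC(C)(C)O)Cc1c(OCOC)cc(OCOC)c2c1OC(c1ccc(OCOC)cc1OCOC)CC2=O | intermediate
13 | norkurarinol (2S,2''R) | C=C(C)[C@H](CCC(C)(C)O)Cc1c(O)cc(O)c2c1O[C@H](c1ccc(O)cc1O)CC2=O | target

## Step count
Total steps: 10.
Longest linear sequence: 9 (Steps 1–6, 8, 9, 10; Step 7 is a parallel branch).

## Three steps most likely to fail
1. **Step 5 (proposed new photochemical alkylation).** Possible problems are O-acylation of the phenolate by the active ester, a homoallyl-radical 1,2-vinyl shift, and dialkylation.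
   - Fallback: use known Ni/Ir metallaphotoredox decarboxylative arylation of free acid 4 with 3'-bromo-2'-hydroxy-4',6'-bis-MOM-acetophenone, made by NBS bromination of bis-MOM acetophenone, with regioisomers separated.
2. **Step 6 (selective bis-MOM protection).** If 6'-OH is left free instead of 2'-OH, the wrong (6-alkyl) flavanone would form.
   - Fallback: skip regiocontrol, take unprotected 7 through Claisen–Schmidt and cyclisation, and separate the 6- and 8-alkyl flavanones by HPLC, as in desmethylxanthohumol isomerisation.
3. **Step 10 (acid deprotection and C-2 epimer separation).** The tertiary alcohol and isopropenyl group are acid-sensitive, and the epimer separation caps the yield near 50%.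
   - Fallback: use bis-allyl ethers instead of MOM (allyl bromide/K2CO3 in Steps 6–7), and remove them at the end with Pd(PPh3)4 under neutral conditions before the HPLC separation.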